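**Plan**
- Retrosynthesis: ring C is cut at C4–C4a (aryllithium acylation), then at the O1–C2 enol ether bond. The C2–C3 and C3–C1′ bonds follow (aldehyde plus diazoacetate with 1,2-aryl shift), and last the pyran ring D (aryl propargyl ether, Claisen rearrangement).
- Forward: ring D is fused onto ring B (steps 1–2), the C2–C3–C4 unit is grown on the ring-B aldehyde (steps 3–5), ring A is attached through O1 (steps 6–7), ring C closes last (step 8), and both silyl ethers fall together (step 9).
- Enabling feature: C4a of resorcinol ring A is ortho to O1, so a bromine at C4a of the aryl enol ether becomes the nucleophile by exchange and ring C closes under base only. The acid-labile 2,2-dimethylpyran ring D on ring B is never exposed to strong acid.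
- Stereochemistry: the target has no stereocentre. The one geometric requirement, aryloxy cis to the ester (Z) in the cyclisation precursor, is set by sulfonylation of a lithium-chelated enolate (step 5) and should be retained in the vinylic substitution (step 7).

Key step: step 8

Assumption: compound 8 is drawn as its hydrogen-bonded Z enol, which equilibrates with the aldehyde tautomer. An ethyl ester and two triisopropylsilyl ethers are chosen, because the alkoxide is lost in step 8 and one fluoride step then frees both phenols.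

**Step 1**
Reactants: 1 2,4-dihydroxy-5-methoxybenzaldehyde; 2 3-chloro-3-methylbut-1-yne
Product: 3 2-hydroxy-5-methoxy-4-[(2-methylbut-3-yn-2-yl)oxy]benzaldehyde
Conditions: DBU, CuCl2 (cat.), MeCN, 0 °C to rt
Reagents that add atoms: none
Why: Copper-catalysed O-propargylation of a phenol with a tertiary propargylic chloride should take the more acidic 4-OH, since the 2-OH is tied to the aldehyde by a hydrogen bond.

**Step 2**
Reactants: 3 2-hydroxy-5-methoxy-4-[(2-methylbut-3-yn-2-yl)oxy]benzaldehyde
Product: 5 5-hydroxy-8-methoxy-2,2-dimethyl-2H-chromene-6-carbaldehyde, via allenyl phenol 4 (not isolated)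
Conditions: N,N-diethylaniline, 190 °C
Reagents that add atoms: none
Why: The aromatic propargyl Claisen rearrangement can only reach C3 (C5 carries the methoxy group), and the allenyl phenol 4 should close to the 2H-chromene by 1,5-hydrogen shift and 6π-electrocyclisation.

**Step 3**
Reactants: 5 5-hydroxy-8-methoxy-2,2-dimethyl-2H-chromene-6-carbaldehyde
Product: 6 8-methoxy-2,2-dimethyl-5-[(triisopropylsilyl)oxy]-2H-chromene-6-carbaldehyde
Conditions: TIPSOTf, 2,6-lutidine, CH2Cl2, 0 °C to rt
Reagents that add atoms: triisopropylsilyl trifluoromethanesulfonate, CC(C)[Si](C(C)C)(C(C)C)OS(=O)(=O)C(F)(F)F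
Why: Silylation with the reactive silyl triflate should overcome the hydrogen bond and the two ortho substituents, and the free phenol must be masked because it would trap the product of step 4 as a benzofuran.

**Step 4**
Reactants: 6 8-methoxy-2,2-dimethyl-5-[(triisopropylsilyl)oxy]-2H-chromene-6-carbaldehyde; 7 ethyl diazoacetate
Product: 8 ethyl (Z)-3-hydroxy-2-{8-methoxy-2,2-dimethyl-5-[(triisopropylsilyl)oxy]-2H-chromen-6-yl}prop-2-enoate
Conditions: HBF4·OEt2 (10 mol %), CH2Cl2, −78 °C, slow addition of 7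
Reagents that add atoms: none
Why: Acid-catalysed addition of the diazo ester to the aldehyde with 1,2-aryl shift and loss of N2 (the aryl-migration variant of the Roskamp homologation) should be favoured over hydride shift by the electron-rich ring with a para ring oxygen, and catalytic acid at −78 °C should spare the silyl ether and ring D.

**Step 5**
Reactants: 8 ethyl (Z)-3-hydroxy-2-{8-methoxy-2,2-dimethyl-5-[(triisopropylsilyl)oxy]-2H-chromen-6-yl}prop-2-enoate
Product: 9 ethyl (Z)-2-{8-methoxy-2,2-dimethyl-5-[(triisopropylsilyl)oxy]-2H-chromen-6-yl}-3-(tosyloxy)prop-2-enoate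
Conditions: TsCl, TMEDA, LiCl, MeCN, −20 to 0 °C
Reagents that add atoms: p-toluenesulfonyl chloride, Cc1ccc(cc1)S(=O)(=O)Cl
Why: O-Sulfonylation of the enolate in which Li+ bridges the enolate and ester oxygens should place the tosyloxy group cis to the ester (Z), and the chelate also keeps the enolate oxygen away from the ortho silyl ether.

**Step 6**
Reactants: 10 4-bromoresorcinol
Product: 11 2-bromo-5-[(triisopropylsilyl)oxy]phenol
Conditions: TIPSCl (1.0 equiv), imidazole, CH2Cl2, 0 °C
Reagents that add atoms: triisopropylsilyl chloride, CC(C)[Si](Cl)(C(C)C)C(C)C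
Why: Silylation with a bulky chlorosilane should take the unhindered OH para to bromine and leave free the OH flanked by bromine.

**Step 7**
Reactants: 9 ethyl (Z)-2-{8-methoxy-2,2-dimethyl-5-[(triisopropylsilyl)oxy]-2H-chromen-6-yl}-3-(tosyloxy)prop-2-enoate; 11 2-bromo-5-[(triisopropylsilyl)oxy]phenol
Product: 12 ethyl (Z)-3-{2-bromo-5-[(triisopropylsilyl)oxy]phenoxy}-2-{8-methoxy-2,2-dimethyl-5-[(triisopropylsilyl)oxy]-2H-chromen-6-yl}prop-2-enoate
Conditions: K2CO3, 18-crown-6 (cat.), MeCN, 0 °C to rt, 1.0 equiv of 11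
Reagents that add atoms: none
Why: In this nucleophilic vinylic substitution (addition–elimination) the tosylate should leave before the C2–C3 bond rotates, so the Z geometry is retained, and one equivalent of phenol at low temperature limits later exchange and isomerisation.

**Step 8**
Reactants: 12 ethyl (Z)-3-{2-bromo-5-[(triisopropylsilyl)oxy]phenoxy}-2-{8-methoxy-2,2-dimethyl-5-[(triisopropylsilyl)oxy]-2H-chromen-6-yl}prop-2-enoate
Product: 15 3-{8-methoxy-2,2-dimethyl-5-[(triisopropylsilyl)oxy]-2H-chromen-6-yl}-7-[(triisopropylsilyl)oxy]-4H-chromen-4-one, via aryllithium 13 (not isolated), via lithium hemiketal alkoxide 14 (not isolated)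
Conditions: n-BuLi (1.05 equiv), THF, −100 °C, then to −20 °C; AcOH quench
Reagents that add atoms: none
Why: n-BuLi exchanges the bromine at C4a to give aryllithium 13, which the Z enol ether places within reach of the ester carbonyl; addition gives alkoxide 14, and loss of ethoxide forms the C4–C4a bond and the pyranone. The closest known reaction type is the Parham cyclisation, an aryl halide–lithium exchange followed by intramolecular acylation by an ester. Ring C closes in a 6-exo-trig mode and no stereocentre is formed. The step needs site control, chemoselectivity and the correct alkene geometry: the position of the halogen alone, rather than the directing effects of the two ring-A oxygens, decides that C4a and not C8 is acylated; exchange at −100 °C should outrun attack of n-BuLi on the α-branched, donor-deactivated acrylate; and only the Z isomer secured in steps 5 and 7 can cyclise. The new ketone is conjugated to O1 and should not accept a second nucleophile at this temperature, and the absence of acid leaves ring D intact.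

**Step 9**
Reactants: 15 3-{8-methoxy-2,2-dimethyl-5-[(triisopropylsilyl)oxy]-2H-chromen-6-yl}-7-[(triisopropylsilyl)oxy]-4H-chromen-4-one
Product: 16 7-hydroxy-3-(5-hydroxy-8-methoxy-2,2-dimethyl-2H-chromen-6-yl)-4H-chromen-4-one
Conditions: TBAF (2.2 equiv), AcOH (2.2 equiv), THF, 0 °C to rt
Reagents that add atoms: none
Why: Fluoride-induced cleavage of both aryl silyl ethers should free the two phenols in one operation, with acetic acid buffering the phenoxides so that the pyranone is not opened and ring D never meets acid.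

**Compound list**
1 | 2,4-dihydroxy-5-methoxybenzaldehyde | COc1cc(C=O)c(O)cc1O | starting material
2 | 3-chloro-3-methylbut-1-yne | C#CC(C)(C)Cl | starting material
3 | 2-hydroxy-5-methoxy-4-[(2-methylbut-3-yn-2-yl)oxy]benzaldehyde | COc1cc(C=O)c(O)cc1OC(C)(C)C#C | intermediate
4 | 2,4-dihydroxy-5-methoxy-3-(3-methylbuta-1,2-dien-1-yl)benzaldehyde (allenyl phenol) | COc1cc(C=O)c(O)c(C=C=C(C)C)c1O | intermediate (not isolated)
5 | 5-hydroxy-8-methoxy-2,2-dimethyl-2H-chromene-6-carbaldehyde | COc1cc(C=O)c(O)c2C=CC(C)(C)Oc12 | intermediate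
6 | 8-methoxy-2,2-dimethyl-5-[(triisopropylsilyl)oxy]-2H-chromene-6-carbaldehyde | COc1cc(C=O)c(O[Si](C(C)C)(C(C)C)C(C)C)c2C=CC(C)(C)Oc12 | intermediate
7 | ethyl diazoacetate | CCOC(=O)C=[N+]=[N-] | starting material
8 | ethyl (Z)-3-hydroxy-2-{8-methoxy-2,2-dimethyl-5-[(triisopropylsilyl)oxy]-2H-chromen-6-yl}prop-2-enoate | CCOC(=O)/C(=C\O)c1cc(OC)c2OC(C)(C)C=Cc2c1O[Si](C(C)C)(C(C)C)C(C)C | intermediate
9 | ethyl (Z)-2-{8-methoxy-2,2-dimethyl-5-[(triisopropylsilyl)oxy]-2H-chromen-6-yl}-3-(tosyloxy)prop-2-enoate | CCOC(=O)/C(=C\OS(=O)(=O)c1ccc(C)cc1)c1cc(OC)c2OC(C)(C)C=Cc2c1O[Si](C(C)C)(C(C)C)C(C)C | intermediate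
10 | 4-bromoresorcinol (4-bromobenzene-1,3-diol) | Oc1ccc(Br)c(O)c1 | starting material
11 | 2-bromo-5-[(triisopropylsilyl)oxy]phenol | Oc1cc(O[Si](C(C)C)(C(C)C)C(C)C)ccc1Br | intermediate
12 | ethyl (Z)-3-{2-bromo-5-[(triisopropylsilyl)oxy]phenoxy}-2-{8-methoxy-2,2-dimethyl-5-[(triisopropylsilyl)oxy]-2H-chromen-6-yl}prop-2-enoate | CCOC(=O)/C(=C\Oc1cc(O[Si](C(C)C)(C(C)C)C(C)C)ccc1Br)c1cc(OC)c2OC(C)(C)C=Cc2c1O[Si](C(C)C)(C(C)C)C(C)C | intermediate
13 | aryllithium: 12 with lithium in place of bromine | CCOC(=O)/C(=C\Oc1cc(O[Si](C(C)C)(C(C)C)C(C)C)ccc1[Li])c1cc(OC)c2OC(C)(C)C=Cc2c1O[Si](C(C)C)(C(C)C)C(C)C | intermediate (not isolated)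
14 | lithium 4-ethoxy-3-{8-methoxy-2,2-dimethyl-5-[(triisopropylsilyl)oxy]-2H-chromen-6-yl}-7-[(triisopropylsilyl)oxy]-4H-chromen-4-olate (racemic at C4) | CCOC1(O[Li])c2ccc(O[Si](C(C)C)(C(C)C)C(C)C)cc2OC=C1c1cc(OC)c2OC(C)(C)C=Cc2c1O[Si](C(C)C)(C(C)C)C(C)C | intermediate (not isolated)
15 | 3-{8-methoxy-2,2-dimethyl-5-[(triisopropylsilyl)oxy]-2H-chromen-6-yl}-7-[(triisopropylsilyl)oxy]-4H-chromen-4-one | COc1cc(-c2coc3cc(O[Si](C(C)C)(C(C)C)C(C)C)ccc3c2=O)c(O[Si](C(C)C)(C(C)C)C(C)C)c2C=CC(C)(C)Oc12 | intermediate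
16 | 7-hydroxy-3-(5-hydroxy-8-methoxy-2,2-dimethyl-2H-chromen-6-yl)-4H-chromen-4-one | COc1cc(-c2coc3cc(O)ccc3c2=O)c(O)c2c1OC(C)(C)C=C2 | target

**Step count**
Total: 9 steps. Longest linear sequence: 8 steps (steps 1, 2, 3, 4, 5, 7, 8, 9); step 6 is the one-step side branch.

**Steps most likely to fail**

1. Step 7. The Z geometry may be lost, either by rotation in the carbanion formed on addition or by later phenoxide-induced exchange, which would drift toward the more stable isomer with aryloxy trans to the ester. The phenoxide may also attack sulfur and remove the tosyl group instead of substituting at C2. The fallback gives up kinetic control and sets out from 8. Deoxychlorination with Ph3P, C2Cl6 and Et3N in MeCN would give ethyl 3-chloro-2-{8-methoxy-2,2-dimethyl-5-[(triisopropylsilyl)oxy]-2H-chromen-6-yl}prop-2-enoate F1 as a mixture of geometric isomers. Substitution of its chloride by 11 (K2CO3, DMF, rt) cannot suffer sulfonyl transfer and would give 12 together with its isomer ethyl (E)-3-{2-bromo-5-[(triisopropylsilyl)oxy]phenoxy}-2-{8-methoxy-2,2-dimethyl-5-[(triisopropylsilyl)oxy]-2H-chromen-6-yl}prop-2-enoate F2. The isomers are separated by chromatography. F2 is returned to a photostationary mixture by triplet-sensitised irradiation (thioxanthone, 365 nm, MeCN), a known behaviour of β-alkoxy- and β-aryloxyacrylates, and more 12 is taken from it. The route is rejoined at 12.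

2. Step 8. n-BuLi may attack the acrylate, by carbonyl addition or by conjugate addition at C2 with loss of the aryloxide, in competition with exchange. The aryllithium may also be protonated or butylated before it acylates. The fallback replaces kinetic bromine–lithium exchange by an ester-tolerant iodine–magnesium exchange and sets out from 9. Purchased 4-iodoresorcinol (Oc1ccc(I)c(O)c1) is mono-silylated as in step 6 to 2-iodo-5-[(triisopropylsilyl)oxy]phenol F3. F3 is joined to 9 as in step 7 to give ethyl (Z)-3-{2-iodo-5-[(triisopropylsilyl)oxy]phenoxy}-2-{8-methoxy-2,2-dimethyl-5-[(triisopropylsilyl)oxy]-2H-chromen-6-yl}prop-2-enoate F4. Treatment with i-PrMgCl·LiCl in THF at −40 °C should give the arylmagnesium chloride F5 (not isolated) without touching the ester, and warming to rt should close ring C. The route is rejoined at 15.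

3. Step 4. Hydride migration may compete with aryl migration and give the β-keto ester, and the acid catalyst may remove the silyl ether or oligomerise the chromene. The fallback is an Arndt–Eistert homologation and sets out from 6. Pinnick oxidation (NaClO2, NaH2PO4, 2-methylbut-2-ene, t-BuOH/H2O) would give 8-methoxy-2,2-dimethyl-5-[(triisopropylsilyl)oxy]-2H-chromene-6-carboxylic acid F6. Ethyl chloroformate and Et3N convert it to the mixed carbonic anhydride F7 (not isolated), and TMSCHN2 gives 2-diazo-1-{8-methoxy-2,2-dimethyl-5-[(triisopropylsilyl)oxy]-2H-chromen-6-yl}ethan-1-one F8. Wolff rearrangement (PhCO2Ag, Et3N, EtOH) gives ethyl 2-{8-methoxy-2,2-dimethyl-5-[(triisopropylsilyl)oxy]-2H-chromen-6-yl}acetate F9. Claisen formylation (NaH, ethyl formate, THF) then gives 8, where the route is rejoined.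

**Further compounds**
F1 | step 7 | ethyl 3-chloro-2-{8-methoxy-2,2-dimethyl-5-[(triisopropylsilyl)oxy]-2H-chromen-6-yl}prop-2-enoate (mixture of geometric isomers) | CCOC(=O)C(=CCl)c1cc(OC)c2OC(C)(C)C=Cc2c1O[Si](C(C)C)(C(C)C)C(C)C
F2 | step 7 | ethyl (E)-3-{2-bromo-5-[(triisopropylsilyl)oxy]phenoxy}-2-{8-methoxy-2,2-dimethyl-5-[(triisopropylsilyl)oxy]-2H-chromen-6-yl}prop-2-enoate | CCOC(=O)/C(=C/Oc1cc(O[Si](C(C)C)(C(C)C)C(C)C)ccc1Br)c1cc(OC)c2OC(C)(C)C=Cc2c1O[Si](C(C)C)(C(C)C)C(C)C
F3 | step 8 | 2-iodo-5-[(triisopropylsilyl)oxy]phenol | Oc1cc(O[Si](C(C)C)(C(C)C)C(C)C)ccc1I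
F4 | step 8 | ethyl (Z)-3-{2-iodo-5-[(triisopropylsilyl)oxy]phenoxy}-2-{8-methoxy-2,2-dimethyl-5-[(triisopropylsilyl)oxy]-2H-chromen-6-yl}prop-2-enoate | CCOC(=O)/C(=C\Oc1cc(O[Si](C(C)C)(C(C)C)C(C)C)ccc1I)c1cc(OC)c2OC(C)(C)C=Cc2c1O[Si](C(C)C)(C(C)C)C(C)C
F5 | step 8 | arylmagnesium chloride: F4 with MgCl in place of iodine (not isolated) | CCOC(=O)/C(=C\Oc1cc(O[Si](C(C)C)(C(C)C)C(C)C)ccc1[Mg]Cl)c1cc(OC)c2OC(C)(C)C=Cc2c1O[Si](C(C)C)(C(C)C)C(C)C
F6 | step 4 | 8-methoxy-2,2-dimethyl-5-[(triisopropylsilyl)oxy]-2H-chromene-6-carboxylic acid | COc1cc(C(=O)O)c(O[Si](C(C)C)(C(C)C)C(C)C)c2C=CC(C)(C)Oc12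
F7 | step 4 | ethoxycarbonyl 8-methoxy-2,2-dimethyl-5-[(triisopropylsilyl)oxy]-2H-chromene-6-carboxylate (mixed anhydride, not isolated) | CCOC(=O)OC(=O)c1cc(OC)c2OC(C)(C)C=Cc2c1O[Si](C(C)C)(C(C)C)C(C)C
F8 | step 4 | 2-diazo-1-{8-methoxy-2,2-dimethyl-5-[(triisopropylsilyl)oxy]-2H-chromen-6-yl}ethan-1-one | COc1cc(C(=O)C=[N+]=[N-])c(O[Si](C(C)C)(C(C)C)C(C)C)c2C=CC(C)(C)Oc12
F9 | step 4 | ethyl 2-{8-methoxy-2,2-dimethyl-5-[(triisopropylsilyl)oxy]-2H-chromen-6-yl}acetate | CCOC(=O)Cc1cc(OC)c2OC(C)(C)C=Cc2c1O[Si](C(C)C)(C(C)C)C(C)C
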